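Ring names used below: A is the oxepane, B the cyclohexane fused to it, C the cyclohexene and D the gem-dimethyl cyclohexanol ring.

**Retrosynthetic overview**

1. Target 27 comes from a Peterson methyl-olefination of β-ketosilane 24. Compound 24 comes from a one-carbon ring expansion (Me3SiCHN2) of cis-hydrindan-2-one 23, so ring C is carried as a cyclopentanone until all four stereocentres of rings C and D are in place.
2. Enabling feature: in ring C the sp2 carbon that bears the methyl group has the unsubstituted =CH–CH2 segment on one side and the CH that carries the CH2CH2 bridge on the other. As the carbonyl of the five-membered precursor it is therefore flanked by CH2 and CH(R), so only CH2 should migrate. Both C/D ring-fusion CH are β to this carbonyl and cannot epimerise.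
3. Ketone 23 comes from a Horner–Wadsworth–Emmons union of the ring A/B aldehyde 8 with β-keto phosphonate 21, followed by convex-face hydrogenation. Phosphonate 21 comes from tricyclic cyclopropyl ketone 18, whose cyclopropane is opened by water with inversion to give the ring D carbinol.
4. Ketone 18 comes from intramolecular cyclopropanation of diazo ketone 17, which traces back through an Eschenmoser–Claisen rearrangement of (R)-alcohol 12 to 4,4-dimethylcyclohexenone 9.
5. Aldehyde 8 comes from lactone 5, made by an epoxide-opening cascade of diepoxy ester 4, itself derived from farnesol 1. Ring order: D is present in 9, then cyclopropane and cyclopentane together, A and B together on the other branch, and C last by expansion.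

Key step: step 19

Assumption: the sense of induction of the two organocatalysts (L-fructose-derived ketone gives S-configured epoxide carbons; quinine-derived primary amine gives the (2S,3S)-epoxy ketone) follows the accepted transition-state models. If either is opposite, the enantiomeric or pseudo-enantiomeric catalyst is used.

**Route**

Step 1
Reactants: 1 (2E,6E)-farnesol
Product: 2 (2E,6E)-farnesyl ethyl carbonate
Conditions: ClCO2Et, pyridine, CH2Cl2, 0 °C
Reagents that add atoms: ethyl chloroformate CCOC(=O)Cl
Why: O-acylation of the primary allylic alcohol; the carbonate deactivates the neighbouring alkene toward the electrophilic oxidant of step 2 and serves as the leaving group in step 3.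

Step 2
Reactants: 2 (2E,6E)-farnesyl ethyl carbonate
Product: 3 (2E,6S,7S,10S)-6,7:10,11-diepoxyfarnesyl ethyl carbonate
Conditions: L-fructose-derived Shi ketone (0.6 equiv), KHSO5 (as 2KHSO5·KHSO4·K2SO4), K2CO3, Bu4NHSO4, MeCN/CH2(OMe)2/aq. Na2B4O7 buffer, 0 °C
Reagents that add atoms: potassium peroxymonosulfate [K+].[O-]S(=O)(=O)OO
Why: Shi epoxidation; the chiral dioxirane should attack the two electron-rich trisubstituted alkenes through the spiro transition state and set the three epoxide stereocentres under catalyst control, while the alkene next to the carbonate is electronically deactivated.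

Step 3
Reactants: 3 (2E,6S,7S,10S)-6,7:10,11-diepoxyfarnesyl ethyl carbonate
Product: 4 ethyl (3E,7S,8S,11S)-7,8:11,12-diepoxy-4,8,12-trimethyltridec-3-enoate
Conditions: CO (10 bar), Pd(OAc)2 (2 mol %), PPh3 (8 mol %), EtOH, 50 °C
Reagents that add atoms: carbon monoxide [C-]#[O+]
Why: Palladium-catalysed decarboxylative carbonylation of an allylic carbonate; zerovalent palladium ionises the carbonate, CO inserts at the unsubstituted allyl terminus and the released ethoxide captures the acyl complex, while the isolated trisubstituted epoxides are not ionised by the catalyst.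

Step 4
Reactants: 4 ethyl (3E,7S,8S,11S)-7,8:11,12-diepoxy-4,8,12-trimethyltridec-3-enoate
Product: 5 ring A/B γ-lactone with secondary OTBS group (trans-fused oxepane/cyclohexane/lactone, all five stereocentres S)
Conditions: TBSOTf, 2,6-di-tert-butyl-4-methylpyridine, CH2Cl2, −78 °C
Reagents that add atoms: tert-butyldimethylsilyl triflate CC(C)(C)[Si](C)(C)OS(=O)(=O)C(F)(F)F
Why: Epoxide-opening oxa/carbacyclisation cascade (cation–olefin cyclisation); silylation of the terminal epoxide triggers endo attack of the inner epoxide oxygen at the CMe2 carbon, the E-alkene opens the epoxonium ion at its tertiary carbon with inversion through a chair, and the ester carbonyl traps the tertiary cation anti (equatorially), so the three epoxide centres dictate the two new ones and loss of the ethyl group gives the trans-fused lactone.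

Step 5
Reactants: 5 ring A/B γ-lactone with secondary OTBS group
Product: 6 ring A/B Weinreb amide with free tertiary hydroxyl
Conditions: MeNH(OMe)·HCl, AlMe3, CH2Cl2, 0 °C to rt
Reagents that add atoms: N,O-dimethylhydroxylamine hydrochloride CNOC.Cl
Why: Aluminium-amide aminolysis of the lactone (Weinreb amide formation), which frees the tertiary hydroxyl without touching a stereocentre.

Step 6
Reactants: 6 ring A/B Weinreb amide with free tertiary hydroxyl
Product: 7 ring A/B Weinreb amide with tertiary OTES and secondary OTBS groups
Conditions: TESOTf, 2,6-lutidine, CH2Cl2, 0 °C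
Reagents that add atoms: triethylsilyl triflate CC[Si](CC)(CC)OS(=O)(=O)C(F)(F)F
Why: Silyl triflate silylation of the hindered tertiary alcohol, needed so that the aldehyde of step 7 cannot close to a lactol and the alcohol cannot add to the enone of step 17.

Step 7
Reactants: 7 ring A/B Weinreb amide with tertiary OTES and secondary OTBS groups
Product: 8 ring A/B aldehyde (CH2CHO on ring B, OTES, OTBS)
Conditions: i-Bu2AlH, THF, −78 °C
Reagents that add atoms: none
Why: Partial reduction of a Weinreb amide; the chelated tetrahedral intermediate survives until work-up, so over-reduction should not occur.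

Step 8
Reactants: 9 4,4-dimethylcyclohex-2-en-1-one
Product: 10 (2S,3S)-2,3-epoxy-4,4-dimethylcyclohexanone
Conditions: 9-amino-9-deoxy-epi-quinine (10 mol %), CF3CO2H (20 mol %), 50 % aq. H2O2, dioxane, 50 °C
Reagents that add atoms: hydrogen peroxide OO
Why: Iminium-catalysed Weitz–Scheffer epoxidation; the chiral primary ammonium salt activates the enone and directs hydroperoxide addition to one face, which sets both epoxide carbons.

Step 9
Reactants: 10 (2S,3S)-2,3-epoxy-4,4-dimethylcyclohexanone
Product: 11 (1S,2R,6S)-2,5,5-trimethyl-7-oxabicyclo[4.1.0]heptan-2-ol (hydroxyl cis to the oxirane oxygen)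
Conditions: MeMgBr, THF, −78 °C
Reagents that add atoms: methylmagnesium bromide C[Mg]Br
Why: Grignard 1,2-addition anti to the C–O bond of the oxirane (Felkin–Anh polar model) should place the hydroxyl cis to the epoxide; the minor diastereomer is removed by chromatography because it would become the enantiomer of 12 in step 10.

Step 10
Reactants: 11 (1S,2R,6S)-2,5,5-trimethyl-7-oxabicyclo[4.1.0]heptan-2-ol
Product: 12 (R)-1,4,4-trimethylcyclohex-2-en-1-ol
Conditions: Cp2TiCl2, Zn dust, THF, rt
Reagents that add atoms: none
Why: Reductive epoxide deoxygenation by two equivalents of Cp2TiCl (trivalent titanium) through C–O homolysis, radical capture and β-elimination of the titanium oxide; it needs no backside attack at the hindered oxirane and leaves the carbinol centre untouched.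

Step 11
Reactants: 12 (R)-1,4,4-trimethylcyclohex-2-en-1-ol
Product: 14 N,N-dimethyl-2-[(1R)-3,6,6-trimethylcyclohex-2-en-1-yl]acetamide, via ketene N,O-acetal 13 (not isolated)
Conditions: MeC(OMe)2NMe2, xylene, 140 °C, removal of MeOH
Reagents that add atoms: N,N-dimethylacetamide dimethyl acetal COC(C)(OC)N(C)C
Why: Eschenmoser–Claisen rearrangement; the suprafacial [3,3] shift transfers the configuration of the C–O bond to the new C–C bond next to the gem-dimethyl carbon and leaves the methyl-bearing trisubstituted alkene needed in step 14.

Step 12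
Reactants: 14 N,N-dimethyl-2-[(1R)-3,6,6-trimethylcyclohex-2-en-1-yl]acetamide
Product: 15 1-[(1R)-3,6,6-trimethylcyclohex-2-en-1-yl]propan-2-one
Conditions: MeLi, Et2O, −78 to 0 °C
Reagents that add atoms: methyllithium [Li]C
Why: Addition of an organolithium to a tertiary amide; the tetrahedral lithium hemiaminal collapses only on work-up, so the reaction should stop at the ketone.

Step 13
Reactants: 15 1-[(1R)-3,6,6-trimethylcyclohex-2-en-1-yl]propan-2-one
Product: 17 1-diazo-3-[(1R)-3,6,6-trimethylcyclohex-2-en-1-yl]propan-2-one, via trifluoroacetyl diketone 16 (not isolated)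
Conditions: LiN(SiMe3)2, THF, −78 °C; CF3CO2CH2CF3; then MsN3, Et3N, H2O, MeCN, rt
Reagents that add atoms: methanesulfonyl azide CS(=O)(=O)N=[N+]=[N-]; 2,2,2-trifluoroethyl trifluoroacetate O=C(OCC(F)(F)F)C(F)(F)F (its atoms stay only in 16)
Why: Detrifluoroacetylative Regitz-type diazo transfer; the kinetic enolate forms at the methyl group, is activated as the trifluoroacetyl diketone and exchanges that acyl group for N2.

Step 14
Reactants: 17 1-diazo-3-[(1R)-3,6,6-trimethylcyclohex-2-en-1-yl]propan-2-one
Product: 18 (1R,2S,5R,9R)-1,6,6-trimethyltricyclo[3.3.1.0(2,9)]nonan-3-one (cyclopentanone and cyclopropane on the same face of ring D)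
Conditions: Rh2(OAc)4 (1 mol %), CH2Cl2, slow addition, rt
Reagents that add atoms: none
Why: Intramolecular carbenoid cyclopropanation of a γ,δ-unsaturated diazo ketone; the two-atom tether lets the carbenoid reach only the alkene face that carries the side chain, so the existing stereocentre sets the three new ones and the C/D ring fusion is forced to be cis.

Step 15
Reactants: 18 (1R,2S,5R,9R)-1,6,6-trimethyltricyclo[3.3.1.0(2,9)]nonan-3-one
Product: 20 tricyclic β-keto phosphonate (P(O)(OEt)2 on the CH2 side of the ketone), via enol phosphate 19 (not isolated)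
Conditions: LiN(i-Pr)2, THF, −78 °C; (EtO)2P(O)Cl; then LiN(i-Pr)2, −78 °C to rt
Reagents that add atoms: diethyl chlorophosphate CCOP(=O)(Cl)OCC
Why: Vinyl phosphate to β-keto phosphonate rearrangement; the ketone can enolise only away from the cyclopropane carbon, so O-phosphorylation and the base-induced 1,3-shift of phosphorus mark the future bridge-bearing carbon regiospecifically (the new centre is configurationally labile and is removed in step 17).

Step 16
Reactants: 20 tricyclic β-keto phosphonate
Product: 21 diethyl [(3aS,4S,7aR)-4-hydroxy-4,7,7-trimethyl-2-oxooctahydro-1H-inden-1-yl]phosphonate (cis-fused; hydroxyl on the face of the ring-fusion hydrogens)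
Conditions: aq. HClO4 (cat.), THF, rt
Reagents that add atoms: water O
Why: Acid-catalysed homoconjugate addition of water to the ketone-activated cyclopropane; the external bond that overlaps with the carbonyl and leads to the methyl-bearing tertiary carbon breaks, and water enters anti to the departing carbon, so inversion should give the tertiary alcohol trans to the five-membered ring.

Step 17
Reactants: 21 diethyl [(3aS,4S,7aR)-4-hydroxy-4,7,7-trimethyl-2-oxooctahydro-1H-inden-1-yl]phosphonate; 8 ring A/B aldehyde
Product: 22 (E)-alkylidene cis-hydrindan-2-one joined to rings A/B through C=CH–CH2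
Conditions: LiCl, DBU, MeCN, rt
Reagents that add atoms: none
Why: Horner–Wadsworth–Emmons olefination under mild LiCl/amine conditions joins the two halves at the phosphonate-marked carbon; the alkene geometry is of no consequence because it is removed in step 18.

Step 18
Reactants: 22 (E)-alkylidene cis-hydrindan-2-one joined to rings A/B
Product: 23 saturated cis-hydrindan-2-one (hydrogen of the bridge-bearing CH cis to both ring-fusion hydrogens)
Conditions: H2 (1 bar), Pd/C, EtOAc, rt
Reagents that add atoms: none
Why: Heterogeneous hydrogenation of the exocyclic enone from the convex face of the cis-hydrindanone (the face of the two ring-fusion hydrogens) should set the last ring stereocentre in the kinetic all-cis sense under neutral, non-epimerising conditions.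

Step 19
Reactants: 23 saturated cis-hydrindan-2-one
Product: 24 ring-expanded β-ketosilane (cis-decalin; SiMe3 on the inserted CH of ring C)
Conditions: AlMe3, Me3SiCHN2 (hexanes), CH2Cl2, −78 to −20 °C
Reagents that add atoms: (trimethylsilyl)diazomethane C[Si](C)(C)C=[N+]=[N-]
Why: AlMe3 converts the free hydroxyl to its aluminium alkoxide and activates the cyclopentanone, Me3SiCHN2 adds to the carbonyl, and the β-oxido diazonium ion loses N2 with a concerted 1,2-shift of the antiperiplanar ring bond, a Tiffeneau–Demjanov-type diazoalkane homologation whose closest known relatives are the AlMe3- or Sc(OTf)3-promoted ring expansions of cycloalkanones with Me3SiCHN2 to β-ketosilanes. No ring is closed by cyclisation: the five-membered ring becomes six-membered ring C by insertion of the CH(SiMe3) unit between the carbonyl carbon and the ring CH2. The migrating carbon is an unsubstituted CH2 and the three existing ring stereocentres (both ring-fusion CH, β to the carbonyl, and the bridge-bearing CH) are not involved, so the all-cis array built on the small ring should pass unchanged into the strained cis-decalin, which equilibrating chemistry on a six-membered ketone would not be expected to hold. The only new stereocentre, CH(SiMe3), is set by the anti geometry of the shift and does not matter because step 20 destroys it. The selectivity needed is migration of CH2 rather than CH(R), secured by the rule that the less substituted carbon migrates in Lewis-acid-promoted diazoalkane insertions and reinforced here by the neopentyl surroundings of CH(R); a second insertion should be suppressed because the bulky α-silyl ketone is far less reactive than 23. The silicon delivered with the inserted carbon marks that carbon as the future vinylic CH, so this one step fixes both the ring size and the position of the ring C double bond.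

Step 20
Reactants: 24 ring-expanded β-ketosilane
Product: 26 bis-silyl ether of the target (OTBS on ring A, OTES on ring B), via beta-silyl alkoxide 25 (not isolated)
Conditions: MeLi (excess), THF, −78 °C; then KOt-Bu, −78 °C to rt
Reagents that add atoms: methyllithium [Li]C
Why: Peterson olefination; MeLi should add anti to the C–Si bond (Felkin–Anh) to give the alkoxide with oxygen and silicon on the same face, which after exchange to potassium undergoes syn elimination, so the double bond can form only between the methyl-bearing carbon and the silicon-bearing carbon.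

Step 21
Reactants: 26 bis-silyl ether of the target
Product: 27 target
Conditions: Bu4NF, THF, 50 °C
Reagents that add atoms: none
Why: Fluoride-induced cleavage of both silyl ethers under non-acidic conditions, which spare the three tertiary C–O bonds and the trisubstituted alkene.

**Compound list**

1 | (2E,6E)-farnesol | CC(C)=CCC/C(C)=C/CC/C(C)=C/CO | starting material
2 | (2E,6E)-farnesyl ethyl carbonate | CCOC(=O)OC/C=C(\C)CC/C=C(\C)CCC=C(C)C | intermediate
3 | (2E,6S,7S,10S)-6,7:10,11-diepoxyfarnesyl ethyl carbonate | CCOC(=O)OC/C=C(\C)CC[C@@H]1O[C@@]1(C)CC[C@@H]1OC1(C)C | intermediate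
4 | ethyl (3E,7S,8S,11S)-7,8:11,12-diepoxy-4,8,12-trimethyltridec-3-enoate | CCOC(=O)C/C=C(\C)CC[C@@H]1O[C@@]1(C)CC[C@@H]1OC1(C)C | intermediate
5 | ring A/B γ-lactone with secondary OTBS group | O=C1C[C@H]2[C@]3(C)CC[C@H](O[Si](C)(C)C(C)(C)C)C(C)(C)O[C@H]3CC[C@]2(C)O1 | intermediate
6 | ring A/B Weinreb amide with free tertiary hydroxyl | CON(C)C(=O)C[C@H]1[C@]2(C)CC[C@H](O[Si](C)(C)C(C)(C)C)C(C)(C)O[C@H]2CC[C@]1(C)O | intermediate
7 | ring A/B Weinreb amide with OTES and OTBS groups | CON(C)C(=O)C[C@H]1[C@]2(C)CC[C@H](O[Si](C)(C)C(C)(C)C)C(C)(C)O[C@H]2CC[C@]1(C)O[Si](CC)(CC)CC | intermediate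
8 | ring A/B aldehyde | O=CC[C@H]1[C@]2(C)CC[C@H](O[Si](C)(C)C(C)(C)C)C(C)(C)O[C@H]2CC[C@]1(C)O[Si](CC)(CC)CC | intermediate
9 | 4,4-dimethylcyclohex-2-en-1-one | CC1(C)CCC(=O)C=C1 | starting material
10 | (2S,3S)-2,3-epoxy-4,4-dimethylcyclohexanone | O=C1CCC(C)(C)[C@@H]2O[C@H]12 | intermediate
11 | (1S,2R,6S)-2,5,5-trimethyl-7-oxabicyclo[4.1.0]heptan-2-ol | C[C@@]1(O)CCC(C)(C)[C@@H]2O[C@H]12 | intermediate
12 | (R)-1,4,4-trimethylcyclohex-2-en-1-ol | C[C@]1(O)C=CC(C)(C)CC1 | intermediate
13 | ketene N,O-acetal of 12 (not isolated) | C=C(N(C)C)O[C@@]1(C)C=CC(C)(C)CC1 | intermediate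
14 | N,N-dimethyl-2-[(1R)-3,6,6-trimethylcyclohex-2-en-1-yl]acetamide | CN(C)C(=O)C[C@@H]1C=C(C)CCC1(C)C | intermediate
15 | 1-[(1R)-3,6,6-trimethylcyclohex-2-en-1-yl]propan-2-one | CC(=O)C[C@@H]1C=C(C)CCC1(C)C | intermediate
16 | trifluoroacetyl diketone (not isolated) | O=C(CC(=O)C(F)(F)F)C[C@@H]1C=C(C)CCC1(C)C | intermediate
17 | 1-diazo-3-[(1R)-3,6,6-trimethylcyclohex-2-en-1-yl]propan-2-one | [N-]=[N+]=CC(=O)C[C@@H]1C=C(C)CCC1(C)C | intermediate
18 | (1R,2S,5R,9R)-1,6,6-trimethyltricyclo[3.3.1.0(2,9)]nonan-3-one | O=C1C[C@@H]2[C@@H]3[C@H]1[C@]3(C)CCC2(C)C | intermediate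
19 | enol phosphate of 18 (not isolated) | CCOP(=O)(OCC)OC1=C[C@@H]2[C@@H]3[C@H]1[C@]3(C)CCC2(C)C | intermediate
20 | tricyclic β-keto phosphonate (phosphorus-bearing carbon labile, drawn undefined) | O=C1C(P(=O)(OCC)OCC)[C@@H]2[C@@H]3[C@H]1[C@]3(C)CCC2(C)C | intermediate
21 | diethyl [(3aS,4S,7aR)-4-hydroxy-4,7,7-trimethyl-2-oxooctahydro-1H-inden-1-yl]phosphonate (phosphorus-bearing carbon labile, drawn undefined) | O=C1C[C@H]2[C@@H](C1P(=O)(OCC)OCC)C(C)(C)CC[C@]2(C)O | intermediate
22 | (E)-alkylidene cis-hydrindan-2-one joined to rings A/B | O=C1C[C@H]2[C@@H](/C1=C\C[C@H]1[C@]3(C)CC[C@H](O[Si](C)(C)C(C)(C)C)C(C)(C)O[C@H]3CC[C@]1(C)O[Si](CC)(CC)CC)C(C)(C)CC[C@]2(C)O | intermediate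
23 | saturated cis-hydrindan-2-one, all-cis | O=C1C[C@H]2[C@@H]([C@@H]1CC[C@H]1[C@]3(C)CC[C@H](O[Si](C)(C)C(C)(C)C)C(C)(C)O[C@H]3CC[C@]1(C)O[Si](CC)(CC)CC)C(C)(C)CC[C@]2(C)O | intermediate
24 | ring-expanded β-ketosilane (silyl-bearing carbon drawn undefined, removed in step 20) | O=C1C([Si](C)(C)C)C[C@H]2[C@@H]([C@@H]1CC[C@H]1[C@]3(C)CC[C@H](O[Si](C)(C)C(C)(C)C)C(C)(C)O[C@H]3CC[C@]1(C)O[Si](CC)(CC)CC)C(C)(C)CC[C@]2(C)O | intermediate
25 | beta-silyl alkoxide (not isolated; drawn as the alcohol, two transient centres undefined) | CC1(O)C([Si](C)(C)C)C[C@H]2[C@@H]([C@@H]1CC[C@H]1[C@]3(C)CC[C@H](O[Si](C)(C)C(C)(C)C)C(C)(C)O[C@H]3CC[C@]1(C)O[Si](CC)(CC)CC)C(C)(C)CC[C@]2(C)O | intermediate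
26 | bis-silyl ether of the target | CC1=CC[C@H]2[C@@H]([C@@H]1CC[C@H]1[C@]3(C)CC[C@H](O[Si](C)(C)C(C)(C)C)C(C)(C)O[C@H]3CC[C@]1(C)O[Si](CC)(CC)CC)C(C)(C)CC[C@]2(C)O | intermediate
27 | target | CC1=CC[C@H]2[C@@H]([C@@H]1CC[C@H]1[C@]3(C)CC[C@H](O)C(C)(C)O[C@H]3CC[C@]1(C)O)C(C)(C)CC[C@]2(C)O | target

**Step count**

- Total step count: 21.
- Longest linear sequence: 14 steps (steps 8 to 21, from 9).
- The ring A/B branch (steps 1 to 7) joins at step 17.

**Steps most likely to fail**

**Step 4.**
- What may go wrong: the cascade may stop early. Proton loss or a hydride shift at the epoxonium ion or at the tertiary cation could compete with C–C bond formation, because the alkene is inductively deactivated by the ester and the ester carbonyl is a weak terminating nucleophile.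
- Fallback: it sets out from 4 and comes back at 5. i-Bu2AlH at low temperature reduces only the ester to the homoallylic alcohol, diepoxy-homofarnesol F1. Its oxygen (silylated in the flask) is a stronger and sterically free terminator.
- The same silyl triflate activation should then end in a tetrahydrofuran instead of a lactone, giving the ring A/B tetrahydrofuran F2.
- RuCl3/NaIO4 oxidation of the OCH2 group of that cyclic ether, a known way from such ethers to γ-lactones, returns 5.

**Step 19.**
- What may go wrong: the silyl marker may be lost by 1,3-migration of silicon to oxygen or by protodesilylation during the reaction or work-up. The later olefination would then have no regiochemical control.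
- Fallback: it sets out from 24 (or from the crude mixture of its desilylated forms) and comes back at 26. Deliberate protodesilylation on silica gel or with dilute acid gives the ring C ketone F3.
- Kinetic deprotonation with LiN(i-Pr)2 at the unhindered CH2, followed by trapping with PhNTf2, gives the enol triflate F4.
- Fe(acac)3-catalysed cross-coupling with MeMgBr installs the methyl group. The alkene position then rests on kinetic enolisation and cross-coupling rather than on silicon.

**Step 11.**
- What may go wrong: exchange at the hindered tertiary hydroxyl may be slow, and the tertiary allylic ketene N,O-acetal may eliminate thermally to the diene. Both compete with a sigmatropic shift that must form a bond next to a quaternary carbon.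
- Fallback: it sets out from 12 and comes back at 15. O-acetylation (Ac2O, DMAP, Et3N) gives the tertiary allylic acetate F5.
- An Ireland–Claisen rearrangement (LiN(i-Pr)2, Me3SiCl, THF, −78 °C to rt, aqueous work-up) runs at or below room temperature with the same suprafacial chirality transfer and gives the acid F6.
- Two equivalents of MeLi convert F6 into ketone 15.

**Further compounds**

F1 | step 4 | (3E,7S,8S,11S)-7,8:11,12-diepoxy-4,8,12-trimethyltridec-3-en-1-ol (diepoxy-homofarnesol) | OCC/C=C(\C)CC[C@@H]1O[C@@]1(C)CC[C@@H]1OC1(C)C
F2 | step 4 | ring A/B tetrahydrofuran with secondary OTBS group | C1C[C@H]2[C@]3(C)CC[C@H](O[Si](C)(C)C(C)(C)C)C(C)(C)O[C@H]3CC[C@]2(C)O1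
F3 | step 19 | ring C ketone (desilylated 24) | O=C1CC[C@H]2[C@@H]([C@@H]1CC[C@H]1[C@]3(C)CC[C@H](O[Si](C)(C)C(C)(C)C)C(C)(C)O[C@H]3CC[C@]1(C)O[Si](CC)(CC)CC)C(C)(C)CC[C@]2(C)O
F4 | step 19 | ring C enol triflate | O=S(=O)(OC1=CC[C@H]2[C@@H]([C@@H]1CC[C@H]1[C@]3(C)CC[C@H](O[Si](C)(C)C(C)(C)C)C(C)(C)O[C@H]3CC[C@]1(C)O[Si](CC)(CC)CC)C(C)(C)CC[C@]2(C)O)C(F)(F)F
F5 | step 11 | (R)-1,4,4-trimethylcyclohex-2-en-1-yl acetate | CC(=O)O[C@@]1(C)C=CC(C)(C)CC1
F6 | step 11 | 2-[(1R)-3,6,6-trimethylcyclohex-2-en-1-yl]acetic acid | OC(=O)C[C@@H]1C=C(C)CCC1(C)C
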